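**Plan** (ring locants: C1 = quaternary carbon, C2 = CH bearing CH2OAr, C3 = methyl-bearing sp2 carbon, C4 = sp2 CH, C5 = CH2, C6 = CH bearing isopropenyl)
- Retrosynthetic cuts, in order: the methyl ester; C=CH2 of the isopropenyl group (back to a C6 acetyl); the C1–CH2 bond of the propanoate arm (back to a C1 carboxyl); C5–H with an allylic shift (back to a C4=C5 alkene with a silyloxy group on C3); ArO–CH2 (back to C2–CHO); last, C2–C3 and C6–C1 together.
- Enabling feature: C3–C4–C5–C6 is a masked butadiene. The C3=C4 alkene beside C5H2 is the allyl-shifted form of a cycloadduct alkene C4=C5 that carries a leaving group on C3. The groups on C2 and C6 are 1,3-cis, as an endo addition to an (E)-diene gives.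
- Forward order: diene 3 comes from opening a pyranone, and dienophile 7 takes two steps. The only new ring, the cyclohexene, is closed in step 4; the coumarin is bought and attached in step 6.
- Helpers: OTBS on C3 (polarises the diene, later the leaving group), CHO on C2 (activator and catalyst handle), CO2tBu on C1 (second activator, leaves as CO2), acetyl on C6 (oxidation-level stand-in for isopropenyl).
- Stereochemistry: C2 and C6 (relative and absolute) come from the catalysed endo Diels–Alder reaction. C1 is set there and set again in step 9 by radical addition anti to the two flanking cis groups.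

Key step: step 4

Assumption: the (S)-diphenylprolinol-derived oxazaborolidinium salt is taken to leave open the face of bound enal 7 that leads to 8; if the sense of induction is the reverse, its (R)-antipode is used and nothing else changes.

**Step 1**
Reactants: 1 6-methyl-2H-pyran-2-one
Product: 3 (3E,5E)-6-[(tert-butyldimethylsilyl)oxy]hepta-3,5-dien-2-one, via lithium dienolate 2 (not isolated)
Conditions: MeLi (1.05 equiv), THF, −78 to 0 °C; then TBSOTf, −78 °C to rt
Reagents that add atoms: methyllithium [Li]C; tert-butyldimethylsilyl trifluoromethanesulfonate C[Si](C)(OS(=O)(=O)C(F)(F)F)C(C)(C)C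
Why: 1,2-addition to the lactone carbonyl and ring opening of the lactolate give the symmetric, delocalised 1,5-dioxapentadienyl anion, which resists a second addition and relaxes to the all-trans form, and the hard silyl electrophile then caps oxygen (nucleophilic ring opening of a 2-pyranone, O-silylation).

**Step 2**
Reactants: 4 2,2-dimethoxyacetaldehyde; 5 tert-butyl 2-(triphenyl-λ5-phosphanylidene)propanoate
Product: 6 tert-butyl (2E)-4,4-dimethoxy-2-methylbut-2-enoate
Conditions: CH2Cl2, rt
Reagents that add atoms: none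
Why: The Wittig reaction of a stabilised, α-branched ylide with an aldehyde should give the (E)-enoate, with the acetal carbon cis to the methyl group.

**Step 3**
Reactants: 6 tert-butyl (2E)-4,4-dimethoxy-2-methylbut-2-enoate
Product: 7 tert-butyl (2E)-2-methyl-4-oxobut-2-enoate
Conditions: Amberlyst-15 (cat.), acetone/H2O 20:1, rt
Reagents that add atoms: water O
Why: Mild acid-catalysed acetal hydrolysis frees the conjugated aldehyde without touching the tert-butyl ester or the alkene geometry.

**Step 4**
Reactants: 3 (3E,5E)-6-[(tert-butyldimethylsilyl)oxy]hepta-3,5-dien-2-one; 7 tert-butyl (2E)-2-methyl-4-oxobut-2-enoate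
Product: 8 tert-butyl (1S,2S,5R,6S)-2-acetyl-5-[(tert-butyldimethylsilyl)oxy]-6-formyl-1,5-dimethylcyclohex-3-ene-1-carboxylate (acetyl, silyloxy, formyl and the methyl on the ester-bearing carbon all on one face)
Conditions: oxazaborolidine from (S)-α,α-diphenylprolinol and o-tolylboronic acid (20 mol %), Tf2NH (18 mol %), CH2Cl2, −78 to −20 °C, 3 (1.5 equiv) added slowly
Reagents that add atoms: none
Why: The boron cation binds the formyl oxygen of 7 rather than its less basic ester, and a concerted but strongly asynchronous Diels–Alder reaction follows, in which the diene terminus α to the acetyl group (future C6) attacks the formyl-β carbon (future C1) first and the bond from the formyl-α carbon (future C2) to the oxygen-bearing terminus (future C3) closes late; the closest known type is the oxazaborolidinium-catalysed enantioselective Diels–Alder reaction of β-methyl-β-alkoxycarbonyl acroleins with donor dienes. One six-membered carbocycle is closed in the suprafacial–suprafacial 4+2 mode. The (E)-alkene of 7 fixes formyl cis to methyl across C2–C1, the endo position of the catalyst-bound formyl group together with the outward acetyl and silyloxy groups of the (E,E)-diene puts the C6 and C3 substituents cis to the formyl group, and the catalyst shields one enal face and so sets the absolute sense. The step needs one regiochemistry, secured by the push–pull polarisation of 3 (silyloxy donor, nucleophilic remote terminus) matched to the formyl-β carbon, and by the fact that the other orientation would have to join two fully substituted carbons. The inward methyl on the silyloxy terminus is tolerated because that terminus bonds late, as in Lewis-acid-promoted cycloadditions of silyloxydienes with a dimethyl-substituted terminus. Cycloaddition at C=C rather than addition at the formyl carbon is favoured by the second acceptor on the alkene and by the damped nucleophilicity of the acyl-substituted dienol ether.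

**Step 5**
Reactants: 8 the cycloadduct aldehyde
Product: 9 tert-butyl (1S,2S,5R,6R)-2-acetyl-5-[(tert-butyldimethylsilyl)oxy]-6-(hydroxymethyl)-1,5-dimethylcyclohex-3-ene-1-carboxylate
Conditions: NaBH4 (0.5 equiv), CH2Cl2/MeOH, −78 °C
Reagents that add atoms: none
Why: Chemoselective borohydride reduction at low temperature should take the aldehyde well before the hindered methyl ketone, and it removes the epimerisable formyl α-position at C2.

**Step 6**
Reactants: 9 the primary alcohol; 10 7-hydroxy-2H-chromen-2-one (umbelliferone)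
Product: 11 tert-butyl (1S,2S,5R,6R)-2-acetyl-5-[(tert-butyldimethylsilyl)oxy]-1,5-dimethyl-6-{[(2-oxo-2H-chromen-7-yl)oxy]methyl}cyclohex-3-ene-1-carboxylate
Conditions: PPh3, DIAD, toluene/THF, 0 to 40 °C
Reagents that add atoms: none
Why: The Mitsunobu etherification of a primary alcohol with an acidic phenol forms the aryl ether under neutral conditions at a carbon that is not a stereocentre.

**Step 7**
Reactants: 11 the aryl ether
Product: 12 tert-butyl (1S,2R,6S)-6-acetyl-1,3-dimethyl-2-{[(2-oxo-2H-chromen-7-yl)oxy]methyl}cyclohex-3-ene-1-carboxylate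
Conditions: Et3SiH (2 equiv), TMSOTf (20 mol %), CH2Cl2, −78 to −30 °C
Reagents that add atoms: none
Why: In this ionic hydrogenation the silyl triflate ionises the tertiary allylic silyl ether to the C3–C4–C5 allyl cation, which should take hydride at the less hindered secondary terminus C5 so that the alkene ends trisubstituted at C3=C4, and no Brønsted acid is present that could protonate the product alkene.

**Step 8**
Reactants: 12 the tert-butyl ester
Product: 13 (1S,2R,6S)-6-acetyl-1,3-dimethyl-2-{[(2-oxo-2H-chromen-7-yl)oxy]methyl}cyclohex-3-ene-1-carboxylic acid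
Conditions: 85 % aq. H3PO4, toluene, rt to 40 °C
Reagents that add atoms: none
Why: Acid-catalysed alkyl–oxygen cleavage of the tert-butyl ester under these mild two-phase conditions should spare the aryl ether, the coumarin, the ketone and the trisubstituted alkene.

**Step 9**
Reactants: 13 the tertiary acid; 14 methyl prop-2-enoate (methyl acrylate)
Product: 16 methyl 3-[(1S,2R,6S)-6-acetyl-1,3-dimethyl-2-{[(2-oxo-2H-chromen-7-yl)oxy]methyl}cyclohex-3-en-1-yl]propanoate, via N-hydroxyphthalimide ester 15 (not isolated)
Conditions: N-hydroxyphthalimide, DIC, DMAP (cat.), CH2Cl2, rt; then MeCN, 14 (3 equiv), Zn, Ni(ClO4)2·6H2O (20 mol %), LiCl, rt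
Reagents that add atoms: none
Why: In this decarboxylative Giese addition, reduction of the redox-active ester releases CO2 and the tertiary C1 radical, which should add to the acrylate on the face opposite the cis acetyl (C6) and aryloxymethyl (C2) neighbours, so the new chain is trans to both and the methyl group stays cis to them.

**Step 10**
Reactants: 16 the methyl ketone
Product: 17 methyl 3-[(1R,2R,6R)-1,3-dimethyl-2-{[(2-oxo-2H-chromen-7-yl)oxy]methyl}-6-(prop-1-en-2-yl)cyclohex-3-en-1-yl]propanoate
Conditions: Zn, CH2Br2, TiCl4 (reagent preformed in THF), CH2Cl2, 0 °C to rt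
Reagents that add atoms: dibromomethane BrCBr
Why: The non-basic Lombardo methylenation converts ketones selectively in the presence of esters and lactones and should not epimerise C6.

**Step 11**
Reactants: 17 the methyl ester
Product: 19 3-[(1R,2R,6R)-1,3-dimethyl-2-{[(2-oxo-2H-chromen-7-yl)oxy]methyl}-6-(prop-1-en-2-yl)cyclohex-3-en-1-yl]propanoic acid (target), via lithium carboxylate 18 (not isolated)
Conditions: LiOH (2 equiv), THF/H2O, 0 °C to rt; then 1 M HCl to pH 2
Reagents that add atoms: lithium hydroxide [Li+].[OH-]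
Why: Saponification of the unhindered primary-chain methyl ester followed by acidification gives the free acid, and no stereocentre lies next to a carbonyl group at this stage.

**Compound list**
1 | 6-methyl-2H-pyran-2-one | CC1=CC=CC(=O)O1 | starting material
2 | lithium (2E,4E)-6-oxohepta-2,4-dien-2-olate | CC(=O)/C=C/C=C(\C)[O-].[Li+] | intermediate
3 | (3E,5E)-6-[(tert-butyldimethylsilyl)oxy]hepta-3,5-dien-2-one | CC(=O)/C=C/C=C(\C)O[Si](C)(C)C(C)(C)C | intermediate
4 | 2,2-dimethoxyacetaldehyde | COC(OC)C=O | starting material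
5 | tert-butyl 2-(triphenyl-λ5-phosphanylidene)propanoate | CC(C(=O)OC(C)(C)C)=P(c1ccccc1)(c1ccccc1)c1ccccc1 | starting material
6 | tert-butyl (2E)-4,4-dimethoxy-2-methylbut-2-enoate | COC(OC)/C=C(\C)C(=O)OC(C)(C)C | intermediate
7 | tert-butyl (2E)-2-methyl-4-oxobut-2-enoate | O=C/C=C(\C)C(=O)OC(C)(C)C | intermediate
8 | tert-butyl (1S,2S,5R,6S)-2-acetyl-5-[(tert-butyldimethylsilyl)oxy]-6-formyl-1,5-dimethylcyclohex-3-ene-1-carboxylate | CC(=O)[C@H]1C=C[C@@](C)(O[Si](C)(C)C(C)(C)C)[C@@H](C=O)[C@]1(C)C(=O)OC(C)(C)C | intermediate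
9 | tert-butyl (1S,2S,5R,6R)-2-acetyl-5-[(tert-butyldimethylsilyl)oxy]-6-(hydroxymethyl)-1,5-dimethylcyclohex-3-ene-1-carboxylate | CC(=O)[C@H]1C=C[C@@](C)(O[Si](C)(C)C(C)(C)C)[C@@H](CO)[C@]1(C)C(=O)OC(C)(C)C | intermediate
10 | 7-hydroxy-2H-chromen-2-one (umbelliferone) | Oc1ccc2ccc(=O)oc2c1 | starting material
11 | tert-butyl (1S,2S,5R,6R)-2-acetyl-5-[(tert-butyldimethylsilyl)oxy]-1,5-dimethyl-6-{[(2-oxo-2H-chromen-7-yl)oxy]methyl}cyclohex-3-ene-1-carboxylate | CC(=O)[C@H]1C=C[C@@](C)(O[Si](C)(C)C(C)(C)C)[C@@H](COc2ccc3ccc(=O)oc3c2)[C@]1(C)C(=O)OC(C)(C)C | intermediate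
12 | tert-butyl (1S,2R,6S)-6-acetyl-1,3-dimethyl-2-{[(2-oxo-2H-chromen-7-yl)oxy]methyl}cyclohex-3-ene-1-carboxylate | CC(=O)[C@H]1CC=C(C)[C@@H](COc2ccc3ccc(=O)oc3c2)[C@]1(C)C(=O)OC(C)(C)C | intermediate
13 | (1S,2R,6S)-6-acetyl-1,3-dimethyl-2-{[(2-oxo-2H-chromen-7-yl)oxy]methyl}cyclohex-3-ene-1-carboxylic acid | CC(=O)[C@H]1CC=C(C)[C@@H](COc2ccc3ccc(=O)oc3c2)[C@]1(C)C(=O)O | intermediate
14 | methyl prop-2-enoate | C=CC(=O)OC | starting material
15 | 1,3-dioxoisoindolin-2-yl (1S,2R,6S)-6-acetyl-1,3-dimethyl-2-{[(2-oxo-2H-chromen-7-yl)oxy]methyl}cyclohex-3-ene-1-carboxylate | CC(=O)[C@H]1CC=C(C)[C@@H](COc2ccc3ccc(=O)oc3c2)[C@]1(C)C(=O)ON1C(=O)c2ccccc2C1=O | intermediate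
16 | methyl 3-[(1S,2R,6S)-6-acetyl-1,3-dimethyl-2-{[(2-oxo-2H-chromen-7-yl)oxy]methyl}cyclohex-3-en-1-yl]propanoate | CC(=O)[C@H]1CC=C(C)[C@@H](COc2ccc3ccc(=O)oc3c2)[C@]1(C)CCC(=O)OC | intermediate
17 | methyl 3-[(1R,2R,6R)-1,3-dimethyl-2-{[(2-oxo-2H-chromen-7-yl)oxy]methyl}-6-(prop-1-en-2-yl)cyclohex-3-en-1-yl]propanoate | C=C(C)[C@H]1CC=C(C)[C@@H](COc2ccc3ccc(=O)oc3c2)[C@]1(C)CCC(=O)OC | intermediate
18 | lithium 3-[(1R,2R,6R)-1,3-dimethyl-2-{[(2-oxo-2H-chromen-7-yl)oxy]methyl}-6-(prop-1-en-2-yl)cyclohex-3-en-1-yl]propanoate | C=C(C)[C@H]1CC=C(C)[C@@H](COc2ccc3ccc(=O)oc3c2)[C@]1(C)CCC(=O)[O-].[Li+] | intermediate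
19 | 3-[(1R,2R,6R)-1,3-dimethyl-2-{[(2-oxo-2H-chromen-7-yl)oxy]methyl}-6-(prop-1-en-2-yl)cyclohex-3-en-1-yl]propanoic acid | C=C(C)[C@H]1CC=C(C)[C@@H](COc2ccc3ccc(=O)oc3c2)[C@]1(C)CCC(=O)O | target

**Total step count:** 11. **Longest linear sequence:** 10 (steps 2–11).

**Steps most likely to fail**

*Step 4.*
- What may go wrong: the cycloaddition may be sluggish, because the vinylogous-ester carbonyl of the diene can tie up the catalyst and the doubly substituted terminus must reach the s-cis form. Addition at the formyl carbon may compete, and endo or facial selectivity may erode.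
- Fallback, from 3 and 7 back to 8: the doubly acceptor-substituted alkene is combined with the diene without any catalyst, in toluene at 80–110 °C or in CH2Cl2 at about 10 kbar. This is a thermal normal-demand Diels–Alder reaction and gives the racemic endo adduct F1. Its enantiomers are separated by preparative chromatography on a cellulose carbamate chiral phase, and the (1S,2S,5R,6S) enantiomer is 8.

*Step 7.*
- What may go wrong: the allyl cation may lose a proton to give a diene or be captured by the neighbouring ester carbonyl. Hydride may arrive at the tertiary terminus, or the ketone may be over-reduced.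
- Fallback, from 11 back to 12: the polar deoxygenation is replaced by a radical one. TBAF in THF frees the tertiary allylic alcohol F2. Methyl chlorooxoacetate with DMAP converts it into the mixed methyl oxalate F3. Bu3SnH/AIBN in refluxing toluene (deoxygenation of a tertiary alkyl oxalate) then generates the allyl radical, which should abstract hydrogen at the secondary terminus C5 and give 12.

*Step 9.*
- What may go wrong: activation of the hindered acid may be slow, the tertiary radical may be reduced before it adds, or the acrylate may attack with poor facial selectivity.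
- Fallback, from 13 back to 16: the C1 stereocentre made in step 4 is kept and the chain is built by polar chemistry.
  1. EDC, DMAP and ethanethiol give the S-ethyl thioester F4.
  2. Fukuyama reduction (Et3SiH, Pd/C, acetone) gives the neopentyl aldehyde F5.
  3. Reductive Knoevenagel alkylation with Meldrum's acid and Hantzsch ester (L-proline cat., EtOH) gives the 5-alkyl Meldrum's acid F6.
  4. Heating F6 in methanol/pyridine opens and decarboxylates it to 16.

**Further compounds**
F1 | step 4 | racemic tert-butyl (1S*,2S*,5R*,6S*)-2-acetyl-5-[(tert-butyldimethylsilyl)oxy]-6-formyl-1,5-dimethylcyclohex-3-ene-1-carboxylate | CC(=O)[C@H]1C=C[C@@](C)(O[Si](C)(C)C(C)(C)C)[C@@H](C=O)[C@]1(C)C(=O)OC(C)(C)C.CC(=O)[C@@H]1C=C[C@](C)(O[Si](C)(C)C(C)(C)C)[C@H](C=O)[C@@]1(C)C(=O)OC(C)(C)C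
F2 | step 7 | tert-butyl (1S,2S,5R,6R)-2-acetyl-5-hydroxy-1,5-dimethyl-6-{[(2-oxo-2H-chromen-7-yl)oxy]methyl}cyclohex-3-ene-1-carboxylate | CC(=O)[C@H]1C=C[C@@](C)(O)[C@@H](COc2ccc3ccc(=O)oc3c2)[C@]1(C)C(=O)OC(C)(C)C
F3 | step 7 | mixed methyl oxalate of F2 at the tertiary allylic oxygen | CC(=O)[C@H]1C=C[C@@](C)(OC(=O)C(=O)OC)[C@@H](COc2ccc3ccc(=O)oc3c2)[C@]1(C)C(=O)OC(C)(C)C
F4 | step 9 | S-ethyl (1S,2R,6S)-6-acetyl-1,3-dimethyl-2-{[(2-oxo-2H-chromen-7-yl)oxy]methyl}cyclohex-3-ene-1-carbothioate | CC(=O)[C@H]1CC=C(C)[C@@H](COc2ccc3ccc(=O)oc3c2)[C@]1(C)C(=O)SCC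
F5 | step 9 | (1S,2R,6S)-6-acetyl-1,3-dimethyl-2-{[(2-oxo-2H-chromen-7-yl)oxy]methyl}cyclohex-3-ene-1-carbaldehyde | CC(=O)[C@H]1CC=C(C)[C@@H](COc2ccc3ccc(=O)oc3c2)[C@]1(C)C=O
F6 | step 9 | 5-{[(1S,2R,6S)-6-acetyl-1,3-dimethyl-2-{[(2-oxo-2H-chromen-7-yl)oxy]methyl}cyclohex-3-en-1-yl]methyl}-2,2-dimethyl-1,3-dioxane-4,6-dione | CC(=O)[C@H]1CC=C(C)[C@@H](COc2ccc3ccc(=O)oc3c2)[C@]1(C)CC4C(=O)OC(C)(C)OC4=O
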